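Numbering runs from the lactone carbonyl C1 through ring carbinol C5, the Z-alkene C6=C7 and the carbinols C9, C11 and C13 to benzylic C15. The plan rests on the C13 acetate being 1,3-anti to the free C11 hydroxyl. An Evans-Tishchenko reduction of a C11 ketone with acetaldehyde creates the C11 carbinol and places the acetate on O13 in one operation, by hydride transfer from an O13-bound hemiacetal. Its precursor is a C13-hydroxy C11-ketone carrying a C9 PMB ether, the Z-alkene and the dihydropyranone ring (O, C1-C5) masked as a methyl lactol ether. It is assembled by a 1,5-anti boron aldol (C12-C13), an acetylide-epoxide coupling (C7-C8) and a hetero-Diels-Alder reaction.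

Key step: step 9

Assumption: the antipode of the aminoindanol ligand (both are sold) that delivers 5S is used in step 1 and its sense is confirmed on the first batch; the anomeric centre (drawn cis, as the endo cycloaddition should give it) is incidental and is erased in step 11.

Step 1
Reactants: 1 (E)-1-methoxybuta-1,3-diene; 2 3-(trimethylsilyl)prop-2-ynal
Product: 3 (2S,6R)-6-methoxy-2-[(trimethylsilyl)ethynyl]-3,6-dihydro-2H-pyran (2,6-cis; ring C2 is C5 of the target)
Conditions: [Cr(L)Cl] (3 mol%; trivalent chromium; H2L = Schiff base of cis-1-amino-2-indanol and 3-(1-adamantyl)-2-hydroxy-5-methylbenzaldehyde), 4 Å MS, neat, rt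
Reagents that add atoms: none
Why: Catalytic asymmetric hetero-Diels-Alder reaction in which the chiral chromium Lewis acid binds the ynal and the electron-rich diene adds through the endo transition state, which should give the 2,6-cis adduct and set C5 (S) under catalyst control; the only ring of the target is thus made first and carried as a base-stable methyl lactol ether.

Step 2
Reactants: 3 (2S,6R)-6-methoxy-2-[(trimethylsilyl)ethynyl]-3,6-dihydro-2H-pyran
Product: 4 (2S,6R)-2-ethynyl-6-methoxy-3,6-dihydro-2H-pyran (fragment A)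
Conditions: K2CO3 (0.2 equiv), MeOH, 0 °C → rt; pentane extraction, cold concentration (volatile)
Reagents that add atoms: none
Why: Protodesilylation of an alkynylsilane by methoxide is fast and, being basic, should leave the acid-labile allylic acetal and both stereocentres untouched.

Step 3
Reactants: 5 (S)-epichlorohydrin; 6 2-methyl-1,3-dithiane
Product: 9 (S)-2-[(2-methyl-1,3-dithian-2-yl)methyl]oxirane (fragment B), via 2-lithio-2-methyl-1,3-dithiane 7 (not isolated), via lithium chlorohydrin alkoxide 8 (not isolated)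
Conditions: n-BuLi, THF, −20 °C; then 5, −78 °C → rt
Reagents that add atoms: none
Why: Dithiane umpolung alkylation in which the lithiated dithiane should open the epoxide at its unsubstituted carbon in preference to displacing chloride, after which the alkoxide closes onto CH2Cl by intramolecular SN2 on warming, so that no bond to the stereocentre is broken and C9 is carried over from 5 (the descriptor stays S).

Step 4
Reactants: 4 (2S,6R)-2-ethynyl-6-methoxy-3,6-dihydro-2H-pyran; 9 (S)-2-[(2-methyl-1,3-dithian-2-yl)methyl]oxirane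
Product: 11 (2R)-1-(2-methyl-1,3-dithian-2-yl)-5-[(2S,6R)-6-methoxy-3,6-dihydro-2H-pyran-2-yl]pent-4-yn-2-ol, via lithium acetylide 10 (not isolated)
Conditions: 4, n-BuLi (1.0 equiv), THF, −78 °C; then 9 (1.3 equiv), DMPU, −78 °C → rt; H2O quench
Reagents that add atoms: none
Why: Alkylation of a lithium acetylide by SN2 opening of the terminal epoxide at its CH2, made feasible by the dipolar cosolvent DMPU in place of BF3·OEt2 (which would ionise the allylic acetal), forms C7-C8 and leaves C9 untouched (its descriptor becomes R only through the change of priorities).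

Step 5
Reactants: 11 (2R)-1-(2-methyl-1,3-dithian-2-yl)-5-[(2S,6R)-6-methoxy-3,6-dihydro-2H-pyran-2-yl]pent-4-yn-2-ol
Product: 13 2-{(2R)-2-[(4-methoxybenzyl)oxy]-5-[(2S,6R)-6-methoxy-3,6-dihydro-2H-pyran-2-yl]pent-4-yn-1-yl}-2-methyl-1,3-dithiane, via sodium alkoxide 12 (not isolated)
Conditions: NaH, THF/DMF (4:1), 0 °C; PMBCl, Bu4NI (cat.), rt
Reagents that add atoms: 4-methoxybenzyl chloride, COc1ccc(CCl)cc1
Why: Williamson etherification through the sodium alkoxide and in situ 4-methoxybenzyl iodide is purely basic and so suits the acetal and the dithiane, and the PMB ether is chosen because the later 1,5-anti aldol needs a benzyl-type β-alkoxy group.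

Step 6
Reactants: 13 2-{(2R)-2-[(4-methoxybenzyl)oxy]-5-[(2S,6R)-6-methoxy-3,6-dihydro-2H-pyran-2-yl]pent-4-yn-1-yl}-2-methyl-1,3-dithiane
Product: 14 (4R)-4-[(4-methoxybenzyl)oxy]-7-[(2S,6R)-6-methoxy-3,6-dihydro-2H-pyran-2-yl]hept-6-yn-2-one
Conditions: MeI (excess), CaCO3, MeCN/H2O (9:1), 40 °C
Reagents that add atoms: water, O
Why: Alkylative dithiane hydrolysis, in which S-methylation makes sulfur a leaving group and water delivers the ketone while solid CaCO3 takes up the HI, should spare the methyl acetal, the PMB ether and the β-alkoxy ketone, and needs no mercury or silver salt that would attack the alkyne.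

Step 7
Reactants: 14 (4R)-4-[(4-methoxybenzyl)oxy]-7-[(2S,6R)-6-methoxy-3,6-dihydro-2H-pyran-2-yl]hept-6-yn-2-one
Product: 15 (4R,6Z)-4-[(4-methoxybenzyl)oxy]-7-[(2S,6R)-6-methoxy-3,6-dihydro-2H-pyran-2-yl]hept-6-en-2-one
Conditions: H2 (1 atm), Pd/CaCO3 poisoned with Pb(OAc)2, quinoline, EtOAc, rt
Reagents that add atoms: none
Why: Semihydrogenation (Lindlar reduction) adds H2 syn on the poisoned palladium surface to give the Z C6=C7 alkene, quinoline arrests reduction there so that the ring alkene and the benzyl ether are spared, and the step comes after sulfur removal so that the catalyst is not poisoned.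

Step 8
Reactants: 15 (4R,6Z)-4-[(4-methoxybenzyl)oxy]-7-[(2S,6R)-6-methoxy-3,6-dihydro-2H-pyran-2-yl]hept-6-en-2-one; 16 3-phenylpropanal
Product: 19 (3R,7R,9Z)-3-hydroxy-7-[(4-methoxybenzyl)oxy]-10-[(2S,6R)-6-methoxy-3,6-dihydro-2H-pyran-2-yl]-1-phenyldec-9-en-5-one, via dicyclohexylboron enolate 17 (not isolated), via boron aldolate 18 (not isolated)
Conditions: Cy2BCl premixed with Et3N, Et2O, 0 °C; 16, −78 → −20 °C; then MeOH, pH 7 buffer, H2O2, 0 °C
Reagents that add atoms: none
Why: 1,5-anti boron aldol of a β-alkoxy methyl ketone, in which Cy2BCl/Et3N enolises kinetically at the methyl group (C12) and the C9 PMB-oxy group orients the boat-like transition state (a contact between its oxygen and the aldehyde C-H) so that C13 should form as R, 1,5-anti to C9; the amine is mixed with the borane first so that no free Lewis acid meets the acetal.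

Step 9
Reactants: 19 (3R,7R,9Z)-3-hydroxy-7-[(4-methoxybenzyl)oxy]-10-[(2S,6R)-6-methoxy-3,6-dihydro-2H-pyran-2-yl]-1-phenyldec-9-en-5-one; 20 acetaldehyde
Product: 22 (3R,5R,7R,9Z)-5-hydroxy-7-[(4-methoxybenzyl)oxy]-10-[(2S,6R)-6-methoxy-3,6-dihydro-2H-pyran-2-yl]-1-phenyldec-9-en-3-yl acetate, via samarium-bound hemiacetal 21 (not isolated)
Conditions: SmI2 (0.3 equiv) added to freshly distilled MeCHO (8 equiv) in THF, −10 °C; then 19, −10 °C; NaHCO3 quench
Reagents that add atoms: none
Why: SmI2 is first consumed by acetaldehyde to give a trivalent samarium alkoxide, the actual catalyst; the C13 hydroxyl of 19 then adds to acetaldehyde, samarium bridges the hemiacetal oxygen and the C11 carbonyl oxygen, and the hemiacetal hydrogen passes intramolecularly to C11 while the hemiacetal carbon collapses to the acetyl carbonyl already attached to O13. This is the Evans-Tishchenko reduction of a β-hydroxy ketone, well established with acetaldehyde and other aldehydes as hydride donors. No ring is closed: the six-membered chair exists only in the transition state and opens as the ester forms. C11 (R) is the only new stereocentre and is controlled by C13, since with the chain substituents equatorial in the chair the hydride reaches the carbonyl face that gives the 1,3-anti relationship. The step needs anti facial selectivity at C11 and acylation of O13 alone among three secondary oxygens, and both are secured by the tether, because hydride and acyl group come from the same O13-bound hemiacetal, O9 is a PMB ether that cannot form one, and O11 emerges only as the free alkoxide. The substrate is otherwise inert because the enoate that divalent samarium could reduce is still a lactol ether and the isolated alkenes do not react, and the low temperature and bicarbonate quench should keep the acetate on O13.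

Step 10
Reactants: 22 (3R,5R,7R,9Z)-5-hydroxy-7-[(4-methoxybenzyl)oxy]-10-[(2S,6R)-6-methoxy-3,6-dihydro-2H-pyran-2-yl]-1-phenyldec-9-en-3-yl acetate
Product: 23 (3R,5R,7R,9Z)-5,7-dihydroxy-10-[(2S,6R)-6-methoxy-3,6-dihydro-2H-pyran-2-yl]-1-phenyldec-9-en-3-yl acetate
Conditions: DDQ (1.3 equiv), CH2Cl2/pH 7 phosphate buffer (10:1), 0 °C
Reagents that add atoms: none
Why: Oxidative PMB cleavage, in which electron transfer from the electron-rich arene to DDQ gives a benzylic oxocarbenium ion that water hydrolyses to the C9 alcohol, runs in a neutral buffer that protects the methyl acetal and stops acetate migration, and any p-methoxybenzylidene acetal formed with the syn C11 hydroxyl would fall to the acid of step 11.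

Step 11
Reactants: 23 (3R,5R,7R,9Z)-5,7-dihydroxy-10-[(2S,6R)-6-methoxy-3,6-dihydro-2H-pyran-2-yl]-1-phenyldec-9-en-3-yl acetate
Product: 24 (3R,5R,7R,9Z)-5,7-dihydroxy-10-[(2S)-6-hydroxy-3,6-dihydro-2H-pyran-2-yl]-1-phenyldec-9-en-3-yl acetate (lactol; both anomers)
Conditions: pyridinium p-toluenesulfonate (0.2 equiv), THF/H2O (3:1), rt
Reagents that add atoms: water, O
Why: Acid-catalysed acetal hydrolysis through the allylic oxocarbenium ion needs only pyridinium tosylate for this activated acetal, which should leave the acetate, the C5-O bond and the Z-alkene alone, and THF replaces acetone so that the syn-1,3-diol cannot be tied up as an acetonide.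

Step 12
Reactants: 24 (3R,5R,7R,9Z)-5,7-dihydroxy-10-[(2S)-6-hydroxy-3,6-dihydro-2H-pyran-2-yl]-1-phenyldec-9-en-3-yl acetate
Product: 25 (3R,5R,7R,9Z)-5,7-dihydroxy-10-[(2S)-6-oxo-3,6-dihydro-2H-pyran-2-yl]-1-phenyldec-9-en-3-yl acetate (CNP0264384.1)
Conditions: activated MnO2 (excess), CH2Cl2, rt
Reagents that add atoms: none
Why: MnO2 oxidises allylic carbinols chemoselectively, so the lactol hydroxyl (the only allylic one) should go to the α,β-unsaturated δ-lactone while the saturated C9 and C11 alcohols stay, and the neutral medium leaves the acetate on O13.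

Compound list
1 | (E)-1-methoxybuta-1,3-diene | CO/C=C/C=C | starting material
2 | 3-(trimethylsilyl)prop-2-ynal | C[Si](C)(C)C#CC=O | starting material
3 | (2S,6R)-6-methoxy-2-[(trimethylsilyl)ethynyl]-3,6-dihydro-2H-pyran | C[Si](C)(C)C#C[C@@H]1CC=C[C@H](OC)O1 | intermediate
4 | (2S,6R)-2-ethynyl-6-methoxy-3,6-dihydro-2H-pyran | C#C[C@@H]1CC=C[C@H](OC)O1 | intermediate
5 | (S)-epichlorohydrin | ClC[C@@H]1CO1 | starting material
6 | 2-methyl-1,3-dithiane | CC1SCCCS1 | starting material
7 | 2-lithio-2-methyl-1,3-dithiane | [Li]C1(C)SCCCS1 | intermediate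
8 | lithium (2S)-1-chloro-3-(2-methyl-1,3-dithian-2-yl)propan-2-olate | CC1(SCCCS1)C[C@H]([O-])CCl.[Li+] | intermediate
9 | (S)-2-[(2-methyl-1,3-dithian-2-yl)methyl]oxirane | CC1(SCCCS1)C[C@H]2CO2 | intermediate
10 | {[(2S,6R)-6-methoxy-3,6-dihydro-2H-pyran-2-yl]ethynyl}lithium | [Li]C#C[C@@H]1CC=C[C@H](OC)O1 | intermediate
11 | (2R)-1-(2-methyl-1,3-dithian-2-yl)-5-[(2S,6R)-6-methoxy-3,6-dihydro-2H-pyran-2-yl]pent-4-yn-2-ol | CC1(SCCCS1)C[C@H](O)CC#C[C@@H]2CC=C[C@H](OC)O2 | intermediate
12 | sodium alkoxide of 11 | CC1(SCCCS1)C[C@H]([O-])CC#C[C@@H]2CC=C[C@H](OC)O2.[Na+] | intermediate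
13 | 2-{(2R)-2-[(4-methoxybenzyl)oxy]-5-[(2S,6R)-6-methoxy-3,6-dihydro-2H-pyran-2-yl]pent-4-yn-1-yl}-2-methyl-1,3-dithiane | CC1(SCCCS1)C[C@H](OCc2ccc(OC)cc2)CC#C[C@@H]3CC=C[C@H](OC)O3 | intermediate
14 | (4R)-4-[(4-methoxybenzyl)oxy]-7-[(2S,6R)-6-methoxy-3,6-dihydro-2H-pyran-2-yl]hept-6-yn-2-one | CC(=O)C[C@H](OCc1ccc(OC)cc1)CC#C[C@@H]2CC=C[C@H](OC)O2 | intermediate
15 | (4R,6Z)-4-[(4-methoxybenzyl)oxy]-7-[(2S,6R)-6-methoxy-3,6-dihydro-2H-pyran-2-yl]hept-6-en-2-one | CC(=O)C[C@H](OCc1ccc(OC)cc1)C/C=C\[C@@H]2CC=C[C@H](OC)O2 | intermediate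
16 | 3-phenylpropanal | O=CCCc1ccccc1 | starting material
17 | dicyclohexylboron enolate of 15 (O-B on C11; C11=C12 methylene) | C=C(OB(C1CCCCC1)C2CCCCC2)C[C@H](OCc3ccc(OC)cc3)C/C=C\[C@@H]4CC=C[C@H](OC)O4 | intermediate
18 | dicyclohexylboron aldolate of 19 (boron on O13) | C1CCCCC1B(C2CCCCC2)O[C@H](CCc3ccccc3)CC(=O)C[C@H](OCc4ccc(OC)cc4)C/C=C\[C@@H]5CC=C[C@H](OC)O5 | intermediate
19 | (3R,7R,9Z)-3-hydroxy-7-[(4-methoxybenzyl)oxy]-10-[(2S,6R)-6-methoxy-3,6-dihydro-2H-pyran-2-yl]-1-phenyldec-9-en-5-one | O[C@H](CCc1ccccc1)CC(=O)C[C@H](OCc2ccc(OC)cc2)C/C=C\[C@@H]3CC=C[C@H](OC)O3 | intermediate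
20 | acetaldehyde | CC=O | starting material
21 | O13 hemiacetal of 19 and acetaldehyde, samarium-bound (drawn as the free hemiacetal) | CC(O)O[C@H](CCc1ccccc1)CC(=O)C[C@H](OCc2ccc(OC)cc2)C/C=C\[C@@H]3CC=C[C@H](OC)O3 | intermediate
22 | (3R,5R,7R,9Z)-5-hydroxy-7-[(4-methoxybenzyl)oxy]-10-[(2S,6R)-6-methoxy-3,6-dihydro-2H-pyran-2-yl]-1-phenyldec-9-en-3-yl acetate | CC(=O)O[C@H](CCc1ccccc1)C[C@H](O)C[C@H](OCc2ccc(OC)cc2)C/C=C\[C@@H]3CC=C[C@H](OC)O3 | intermediate
23 | (3R,5R,7R,9Z)-5,7-dihydroxy-10-[(2S,6R)-6-methoxy-3,6-dihydro-2H-pyran-2-yl]-1-phenyldec-9-en-3-yl acetate | CC(=O)O[C@H](CCc1ccccc1)C[C@H](O)C[C@H](O)C/C=C\[C@@H]1CC=C[C@H](OC)O1 | intermediate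
24 | (3R,5R,7R,9Z)-5,7-dihydroxy-10-[(2S)-6-hydroxy-3,6-dihydro-2H-pyran-2-yl]-1-phenyldec-9-en-3-yl acetate (anomer mixture) | CC(=O)O[C@H](CCc1ccccc1)C[C@H](O)C[C@H](O)C/C=C\[C@@H]1CC=CC(O)O1 | intermediate
25 | (3R,5R,7R,9Z)-5,7-dihydroxy-10-[(2S)-6-oxo-3,6-dihydro-2H-pyran-2-yl]-1-phenyldec-9-en-3-yl acetate | CC(=O)O[C@H](CCc1ccccc1)C[C@H](O)C[C@H](O)C/C=C\[C@@H]1CC=CC(=O)O1 | target

Total step count: 12
Longest linear sequence: 11 steps (steps 1, 2 and 4 to 12, from 1 and 2)

Steps most likely to fail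

Step 4. Without a Lewis acid the epoxide opening may be slow and incomplete, and long warming may erode the acetylide and lose the volatile alkyne. The fallback sets out from 9 and comes back at 13. Epoxide 9 would be opened with LiC≡CH·H2NCH2CH2NH2 in DMSO at rt to give (2R)-1-(2-methyl-1,3-dithian-2-yl)pent-4-yn-2-ol F1. NaH, PMBCl and Bu4NI would give 2-{(2R)-2-[(4-methoxybenzyl)oxy]pent-4-yn-1-yl}-2-methyl-1,3-dithiane F2. n-BuLi and then DMF, with an inverse quench into aqueous KH2PO4, would give (5R)-5-[(4-methoxybenzyl)oxy]-6-(2-methyl-1,3-dithian-2-yl)hex-2-ynal F3. The chromium-catalysed hetero-Diels-Alder reaction of F3 with 1 under the conditions of step 1 would then build the ring last and give 13, so that C7-C8 is made before any acetal exists.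

Step 8. The 1,5-anti facial selectivity may be insufficient with an unbranched aldehyde, or the chloroborane may ionise the allylic acetal. The fallback sets out from 5 and comes back at 19; it takes C13 from a bought epoxide instead of from induction. Bought 2-(tert-butyldimethylsilyl)-1,3-dithiane would be lithiated (t-BuLi, Et2O, −78 → −45 °C) and added to bought (R)-2-(2-phenylethyl)oxirane. Addition of 5 in THF/HMPA would trigger the 1,4-Brook rearrangement, and the relayed dithiane anion would open 5 and close as in step 3 to give 2-[(2R)-2-(tert-butyldimethylsilyloxy)-4-phenylbutyl]-2-[(2S)-oxiran-2-ylmethyl]-1,3-dithiane F4. Acetylide 10 would open F4 as in step 4 to (2R)-1-{2-[(2R)-2-(tert-butyldimethylsilyloxy)-4-phenylbutyl]-1,3-dithian-2-yl}-5-[(2S,6R)-6-methoxy-3,6-dihydro-2H-pyran-2-yl]pent-4-yn-2-ol F5. NaH/PMBCl would give 2-[(2R)-2-(tert-butyldimethylsilyloxy)-4-phenylbutyl]-2-{(2R)-2-[(4-methoxybenzyl)oxy]-5-[(2S,6R)-6-methoxy-3,6-dihydro-2H-pyran-2-yl]pent-4-yn-1-yl}-1,3-dithiane F6. MeI/CaCO3 would give (3R,7R)-3-(tert-butyldimethylsilyloxy)-7-[(4-methoxybenzyl)oxy]-10-[(2S,6R)-6-methoxy-3,6-dihydro-2H-pyran-2-yl]-1-phenyldec-9-yn-5-one F7. Semihydrogenation as in step 7 would give (3R,7R,9Z)-3-(tert-butyldimethylsilyloxy)-7-[(4-methoxybenzyl)oxy]-10-[(2S,6R)-6-methoxy-3,6-dihydro-2H-pyran-2-yl]-1-phenyldec-9-en-5-one F8. HF·pyridine buffered with pyridine in THF at 0 °C would then remove the silyl group and give 19.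

Step 10. Hydrolytic cleavage may be incomplete: the syn C11 hydroxyl may trap the benzylic cation as a cyclic acetal, which DDQ may over-oxidise to a 4-methoxybenzoate. The fallback sets out from 22 and comes back at 24; it makes the cyclic acetal on purpose. DDQ under anhydrous conditions (4 Å MS, CH2Cl2, 0 °C) would convert 22 into the all-cis O9,O11 p-methoxybenzylidene acetal (2-(4-methoxyphenyl)-1,3-dioxane, C13 acetate retained) F9. AcOH/THF/H2O (3:1:1) at rt would then cleave this acetal and the methyl lactol ether together and give 24 directly.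

Further compounds
F1 | step 4 | (2R)-1-(2-methyl-1,3-dithian-2-yl)pent-4-yn-2-ol | CC1(SCCCS1)C[C@H](O)CC#C
F2 | step 4 | 2-{(2R)-2-[(4-methoxybenzyl)oxy]pent-4-yn-1-yl}-2-methyl-1,3-dithiane | CC1(SCCCS1)C[C@H](OCc2ccc(OC)cc2)CC#C
F3 | step 4 | (5R)-5-[(4-methoxybenzyl)oxy]-6-(2-methyl-1,3-dithian-2-yl)hex-2-ynal | CC1(SCCCS1)C[C@H](OCc2ccc(OC)cc2)CC#CC=O
F4 | step 8 | 2-[(2R)-2-(tert-butyldimethylsilyloxy)-4-phenylbutyl]-2-[(2S)-oxiran-2-ylmethyl]-1,3-dithiane | CC(C)(C)[Si](C)(C)O[C@H](CCc1ccccc1)CC2(SCCCS2)C[C@H]3CO3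
F5 | step 8 | (2R)-1-{2-[(2R)-2-(tert-butyldimethylsilyloxy)-4-phenylbutyl]-1,3-dithian-2-yl}-5-[(2S,6R)-6-methoxy-3,6-dihydro-2H-pyran-2-yl]pent-4-yn-2-ol | CC(C)(C)[Si](C)(C)O[C@H](CCc1ccccc1)CC2(SCCCS2)C[C@H](O)CC#C[C@@H]3CC=C[C@H](OC)O3
F6 | step 8 | 2-[(2R)-2-(tert-butyldimethylsilyloxy)-4-phenylbutyl]-2-{(2R)-2-[(4-methoxybenzyl)oxy]-5-[(2S,6R)-6-methoxy-3,6-dihydro-2H-pyran-2-yl]pent-4-yn-1-yl}-1,3-dithiane | CC(C)(C)[Si](C)(C)O[C@H](CCc1ccccc1)CC2(SCCCS2)C[C@H](OCc3ccc(OC)cc3)CC#C[C@@H]4CC=C[C@H](OC)O4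
F7 | step 8 | (3R,7R)-3-(tert-butyldimethylsilyloxy)-7-[(4-methoxybenzyl)oxy]-10-[(2S,6R)-6-methoxy-3,6-dihydro-2H-pyran-2-yl]-1-phenyldec-9-yn-5-one | CC(C)(C)[Si](C)(C)O[C@H](CCc1ccccc1)CC(=O)C[C@H](OCc2ccc(OC)cc2)CC#C[C@@H]3CC=C[C@H](OC)O3
F8 | step 8 | (3R,7R,9Z)-3-(tert-butyldimethylsilyloxy)-7-[(4-methoxybenzyl)oxy]-10-[(2S,6R)-6-methoxy-3,6-dihydro-2H-pyran-2-yl]-1-phenyldec-9-en-5-one | CC(C)(C)[Si](C)(C)O[C@H](CCc1ccccc1)CC(=O)C[C@H](OCc2ccc(OC)cc2)C/C=C\[C@@H]3CC=C[C@H](OC)O3
F9 | step 10 | all-cis O9,O11 p-methoxybenzylidene acetal of 23 (2-(4-methoxyphenyl)-1,3-dioxane; C13 acetate retained) | CC(=O)O[C@H](CCc1ccccc1)C[C@H]2C[C@@H](C/C=C\[C@@H]3CC=C[C@H](OC)O3)O[C@@H](c4ccc(OC)cc4)O2
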